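Readings and results stem from a simulated flask for an exercise; noise was put on by code.

The amounts in this flask bound one product before any rate is known: each L costs one E, and E is charged at 1.00 mM against 10 mM of Q, so E is the limiting reagent of X + E → L.

- dusk: Q 10 mM; Z 40 mM; E 1 mM; the very flask that is asked about, followed so far
- flask: Q 10 mM; Z 40.0 mM; E 1.00 mM; time 10 min

- dusk (time / s: Q / %, X / %): 15.0: 54.3, 44.6; 40.0: 21.8, 71.8; 80.0: 5.3, 78.9; 120: 1.6, 76.0

(readings scatter by 0.3 percentage points)

1. how much Q there is at 10 min, in percent of the Q charged
2. how much X there is at 10 min, in percent of the Q charged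
3. how much D there is at 10 min, in percent of the Q charged
4. how much J there is at 10 min, in percent of the Q charged

c = E charged / Q charged = 10.0%, the E ceiling, the most L the charges allow, in percent of the Q charged.

By hand, more E raises c in proportion and more Q lowers it. Z and the time stand nowhere in the ratio; they move the division of the remainder among X, D, J and G. L is thus the small correction, and the remainder the large part.

The readings suggest how soon c is reached. Let S = 100 − Q − X, in percent of the Q charged, the shortfall held by D, J, G and L. In two equal spans it grows:

from 40.0 s to 80.0 s: 9.4 percentage points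
from 80.0 s to 120 s: 6.6 points

S slows while X stays high, which reads as the E step fading within minutes. At 120 s, S reads 22.4%, above c, so, within the scatter of the readings, at least 12 points already lies in D, J and G. The reckoning here commits to a sum, not a split: L at c by the asked time, and X + D + J + G = 90.0%.

The forecast gives Q 0%, X 33%, D 46% and J 11%, with L near 8%, and says of D, J and G: “The split is unconstrained by the data”.

The flask gives Q 0%, X 43.0%, D 2.81% and J 16.2%.

    Q + Z → X (k = 1.10 M⁻¹ s⁻¹)
    Z + X → D (k = 0.0540 M⁻¹ s⁻¹)
    Z + D → J (k = 0.880 M⁻¹ s⁻¹)
    Z + J → G (k = 0.170 M⁻¹ s⁻¹)
    X + E → L (k = 2.50 M⁻¹ s⁻¹)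

In this flask L stands at 10.0%, with 0.0141% of the E charge left, and X, D, J and G sum to 90.0%. The forecast parts from the flask on D, 46% against 2.81%. The half-life of D by Z + D → J alone, the other concentrations as charged, is 0.33 min. The half-life of X by its own step with Z alone, the other concentrations as charged, is longer, 5.3 min. The neighbour charged with 6.0 mM of Q has c = 16.7%, leaving 83.3% for the adducts. That neighbour keeps 0.931% of its E, holds L at 16.5%, and has X, D, J and G summing to 83.5%.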